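Wednesday's run and Thursday's run differ in the free catalyst charged, by a factor of 2.30, yet after 2.50 h their left-handed product stands at 32% and 37%, a smaller factor of 1.16.

| setting | Wednesday's | Thursday's | flask |
|---|---|---|---|
| left-handed substrate | 2 M | 2 M | 2.0 M |
| right-handed substrate | 2 M | 2 M | 2.0 M |
| gas | 200 mM (held) | 200 mM (held) | 200 mM (held) |
| free catalyst | 0.74 mM | 1.7 mM | 1.1 mM |
| remark | run made earlier | run made earlier |  |

| run | time / h | left-handed product / % |
|---|---|---|
| Wednesday's | 0.200 | 2 |
| Wednesday's | 0.333 | 4 |
| Wednesday's | 0.417 | 4 |
| Wednesday's | 0.667 | 11 |
| Wednesday's | 1.00 | 12 |
| Wednesday's | 1.50 | 19 |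
| Wednesday's | 2.50 | 32 |
| Thursday's | 0.200 | 3 |
| Thursday's | 0.333 | 7 |
| Thursday's | 0.417 | 7 |
| Thursday's | 0.667 | 12 |
| Thursday's | 1.00 | 14 |
| Thursday's | 1.50 | 23 |
| Thursday's | 2.50 | 37 |

(each reading ± 1.5 percentage points)

- free catalyst is single-handed; left-handed substrate and right-handed substrate are mirror images of each other, charged as a racemate, each of them at the stated concentration
- at the start none of coupling partner is dissolved
- the earlier runs were read with a standard deviation of 1.5 percentage points
- on the list of suspects stand: free catalyst + left-handed substrate <-> catalyst intermediate A; free catalyst + right-handed substrate <-> catalyst intermediate B; coupling partner + catalyst intermediate A -> free catalyst + left-handed product; coupling partner + catalyst intermediate B -> free catalyst + right-handed product; coupling partner -> decomposed reagent; gas <-> coupling partner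

- apparent order in free catalyst when 30% of the left-handed substrate and right-handed substrate together are converted (percent change of the rate of making left-handed product for one percent more free catalyst charged)
- factor on the rate of making left-handed product when 30% of the left-handed substrate and right-handed substrate together are converted if free catalyst is charged twice over

At the start no coupling partner is dissolved, so the first product waits for the gas. That wait is too short to read: from 0.200 h to 2.50 h in Thursday's run, time grows 12.5-fold and the product 12.3-fold, with a scatter of 1.5 percentage points on each reading. The middle is this straight line, and Wednesday's run passes the conversion asked about before its last reading, since left-handed product by itself exceeds 30% there. The end lies beyond the readings: Thursday's last reading stands for 74.0% of the left-handed substrate charged.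

Product that grows less than the catalyst charged is read here as a supply, with gas becoming coupling partner as the suspected rate-limiting step. On this reading, catalyst intermediate A and catalyst intermediate B compete for coupling partner with decomposition and return to gas, and capture takes the share C/(C+H) of the supply, C being the catalyst charged. The last readings give 0.233 mM for H, the half-capture charge: the catalyst charge at which capture and losses take equal parts of the supply. The apparent order is then the small correction H/(H+C), which this reckoning puts at 0.175 for the flask's 1.1 mM, and doubling the charge multiplies the rate by 1.10.

The forecast gives 0.17 (0.06 to 0.32) and 1.1 (1.03 to 1.22), on the ground: “That points to supply of the coupling partner from the gas as the main limit”. The flask gives 0.19 and 1.09.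

    free catalyst + left-handed substrate ⇌ catalyst intermediate A (K = 0.420 M⁻¹, k = 8700 M⁻¹ h⁻¹)
    free catalyst + right-handed substrate ⇌ catalyst intermediate B (K = 1.30 M⁻¹, k = 1200 M⁻¹ h⁻¹)
    coupling partner + catalyst intermediate A → free catalyst + left-handed product (k = 57000 M⁻¹ h⁻¹)
    coupling partner + catalyst intermediate B → free catalyst + right-handed product (k = 19000 M⁻¹ h⁻¹)
    coupling partner → decomposed reagent (k = 0.490 h⁻¹)
    gas ⇌ coupling partner, rate k6*(csat - [coupling partner]) (kL = 6.50 h⁻¹)

In the flask at 2.00 h, coupling partner stands at 0.0532 M, a quarter of its saturation value of 200 mM. With H, the flask's catalyst charge corresponds to a capture share of 82.5%, and Thursday's charge of 1.7 mM to an apparent order of 0.121.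

The data come from a simulation from invented constants; noise was put on by code.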